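**Plan**

- Retrosynthesis: the two benzyl C–O bonds go last (acid and phenol both masked as benzyl). The ketone is traced back to a benzylic carbinol and the CH2OH group to a methyl ester. The aroyl C(=O)–C2 bond is then cut (Claisen acylation) and the aryl-O–CH2 ether bond (Williamson), leaving two derivatives of syringic acid and methyl bromoacetate.
- Forward: no ring is formed. The ether bond is made first, then the C–C bond by acylation of the aryloxyacetate enolate, giving a racemic 2-aryloxy-3-oxo ester.
- Enabling feature: in that ester, C2 (carrying H and the aryloxy oxygen) lies between the aryl ketone carbon C3 and the ester carbon C1, so it epimerises freely through the enol. The two benzene rings are spectators.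
- Stereochemistry: a Ru/TsDPEN transfer hydrogenation with dynamic kinetic resolution sets C2 (S) and C3 (R). C3 is oxidised away later; C2 becomes the (R) centre of the target with no change in geometry, because ester→CH2OH and carbinol→ketone swap the CIP ranks.
- Finish: DDQ restores the ketone and a single neutral hydrogenolysis removes both benzyl groups, so C2 never meets base once it is α to a ketone.

Key step: step 6

Assumption: the (S,S)-TsDPEN catalyst is taken to attack the ketone face it attacks in simple aryl ketones (giving 3R here) and to favour the syn isomer as with 2-alkoxy-3-oxo esters. Only 2S in 11 matters, since C3 is erased in step 8; if the substrate gave the opposite sense at C2, the (R,R) catalyst would be used.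

**Step 1**
Reactants: 1 syringic acid; 2 benzyl bromide
Product: 3 benzyl 4-hydroxy-3,5-dimethoxybenzoate
Conditions: BnBr (1.05 equiv), KHCO3 (1.2 equiv), DMF, 40 °C
Reagents that add atoms: benzyl bromide (compound 2), BrCc1ccccc1
Why: Carboxylate O-alkylation (SN2): hydrogencarbonate ionises only the carboxylic acid and leaves the flanked phenol (pKa about 9–10) protonated, so benzyl bromide should esterify without etherifying.

**Step 2**
Reactants: 3 benzyl 4-hydroxy-3,5-dimethoxybenzoate; 4 methyl bromoacetate
Product: 5 methyl 2-[4-(benzyloxycarbonyl)-2,6-dimethoxyphenoxy]acetate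
Conditions: K2CO3, acetone, reflux
Reagents that add atoms: methyl bromoacetate (compound 4), COC(=O)CBr
Why: Williamson ether synthesis: the phenoxide of 3 should displace bromide from the unhindered α-bromo ester despite the two ortho methoxy groups, as is routine for syringyl aryloxyacetates.

**Step 3**
Reactants: 1 syringic acid; 2 benzyl bromide
Product: 7 4-(benzyloxy)-3,5-dimethoxybenzoic acid, via benzyl O-benzylsyringate 6 (not isolated)
Conditions: BnBr (2.3 equiv), K2CO3, DMF, 60 °C; then aq NaOH, MeOH, 70 °C; aq HCl
Reagents that add atoms: benzyl bromide (compound 2), BrCc1ccccc1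
Why: Williamson etherification with concurrent carboxylate benzylation, then saponification of the benzyl ester in the same flask; the aryl benzyl ether is inert to hydroxide, so acid 7 should precipitate on acidification.

**Step 4**
Reactants: 7 4-(benzyloxy)-3,5-dimethoxybenzoic acid
Product: 8 1-[4-(benzyloxy)-3,5-dimethoxybenzoyl]-1H-imidazole
Conditions: CDI (1.1 equiv), THF, rt; evaporation, CH2Cl2/cold water wash
Reagents that add atoms: 1,1'-carbonyldiimidazole (CDI), O=C(n1ccnc1)n1ccnc1
Why: Staab activation: CDI converts the acid into the N-acylimidazole with loss of CO2 and imidazole under neutral conditions, giving an acyl donor reactive enough for an ester enolate and free of chloride and acid.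

**Step 5**
Reactants: 5 methyl 2-[4-(benzyloxycarbonyl)-2,6-dimethoxyphenoxy]acetate; 8 1-[4-(benzyloxy)-3,5-dimethoxybenzoyl]-1H-imidazole
Product: 10 racemic methyl 3-[4-(benzyloxy)-3,5-dimethoxyphenyl]-2-[4-(benzyloxycarbonyl)-2,6-dimethoxyphenoxy]-3-oxopropanoate, via chelated lithium ester enolate 9 (not isolated)
Conditions: LiHMDS (2.1 equiv), THF, −78 °C; then 8, −78 → −20 °C; sat. aq NH4Cl
Reagents that add atoms: none
Why: Crossed Claisen condensation (C-acylation of a lithium ester enolate by an N-acylimidazole): the second equivalent of base turns the more acidic 1,3-dicarbonyl product into its enolate as it forms, which should prevent proton transfer to unreacted enolate and a second acylation; C2 is formed racemic by design.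

**Step 6**
Reactants: 10 racemic methyl 3-[4-(benzyloxy)-3,5-dimethoxyphenyl]-2-[4-(benzyloxycarbonyl)-2,6-dimethoxyphenoxy]-3-oxopropanoate
Product: 11 methyl (2S,3R)-3-[4-(benzyloxy)-3,5-dimethoxyphenyl]-2-[4-(benzyloxycarbonyl)-2,6-dimethoxyphenoxy]-3-hydroxypropanoate (syn)
Conditions: RuCl(p-cymene)[(S,S)-TsDPEN] (2 mol %), HCO2H/Et3N (5:2), CH2Cl2, 30 °C
Reagents that add atoms: none
Why: Noyori–Ikariya asymmetric transfer hydrogenation run as a dynamic kinetic resolution, the reaction type established for 2-alkoxy- and 2-amido-3-oxo esters: the Ru amide dehydrogenates formate, and the Ru–H/N–H pair passes hydride and proton to the C3 ketone through an outer-sphere six-membered transition state, forming the benzylic C–H bond. No ring is closed and no skeletal bond is made. C3 is set by the catalyst, the aryl group of the ketone lying under the η6-cymene ligand (CH/π contact), which with the (S,S) ligand should give 3R as for other aryl ketones. C2 is set by the kinetic resolution: in HCO2H/Et3N the enantiomers of 10 interconvert through the enol of the 1,3-dicarbonyl faster than either is reduced, and the catalyst should reduce the (2S)-enantiomer preferentially to give the syn isomer, as 2-alkoxy analogues do. The step needs high syn selectivity (because C3 is later erased, the diastereomer ratio becomes the enantiomer ratio at C2) and chemoselectivity for the ketone, secured by the doubly activated C2–H, by the slow hydride transfer to the electron-rich aroyl group that lets equilibration keep pace, and by the inertness of esters and benzyl groups to this catalyst. Once reduced, C2 is flanked only by an ester and a carbinol and should hold its configuration under the mildly acidic conditions.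

**Step 7**
Reactants: 11 methyl (2S,3R)-3-[4-(benzyloxy)-3,5-dimethoxyphenyl]-2-[4-(benzyloxycarbonyl)-2,6-dimethoxyphenoxy]-3-hydroxypropanoate
Product: 12 benzyl 4-{[(1R,2R)-1-[4-(benzyloxy)-3,5-dimethoxyphenyl]-1,3-dihydroxypropan-2-yl]oxy}-3,5-dimethoxybenzoate
Conditions: LiBH4 (1.5 equiv), THF, 0 °C; sat. aq NH4Cl
Reagents that add atoms: none
Why: Hydroxyl-assisted borohydride reduction: the methyl ester, activated by the α-aryloxy group and by the neighbouring C3 alkoxyborohydride, should be reduced far faster than the electron-rich conjugated benzyl benzoate, and no base able to epimerise C2 is present (the descriptor at C2 changes from S to R only through the CIP ranks).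

**Step 8**
Reactants: 12 benzyl 4-{[(1R,2R)-1-[4-(benzyloxy)-3,5-dimethoxyphenyl]-1,3-dihydroxypropan-2-yl]oxy}-3,5-dimethoxybenzoate
Product: 13 benzyl 4-{[(2R)-1-[4-(benzyloxy)-3,5-dimethoxyphenyl]-3-hydroxy-1-oxopropan-2-yl]oxy}-3,5-dimethoxybenzoate
Conditions: DDQ (1.2 equiv), CH2Cl2, rt
Reagents that add atoms: none
Why: DDQ dehydrogenation of an electron-rich benzylic alcohol (hydride abstraction assisted by the para alkoxy group), the selective oxidation known for β-aryl ether 1,3-diols of this type; the primary alcohol should remain, and the weakly acidic medium should leave C2, now α to the ketone, untouched.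

**Step 9**
Reactants: 13 benzyl 4-{[(2R)-1-[4-(benzyloxy)-3,5-dimethoxyphenyl]-3-hydroxy-1-oxopropan-2-yl]oxy}-3,5-dimethoxybenzoate
Product: 14 4-{[(2R)-3-hydroxy-1-(4-hydroxy-3,5-dimethoxyphenyl)-1-oxopropan-2-yl]oxy}-3,5-dimethoxybenzoic acid (CNP0511559.1)
Conditions: H2 (1 atm), 10% Pd/C, EtOAc, rt; filtration through Celite
Reagents that add atoms: none
Why: Palladium-catalysed hydrogenolysis of the benzyl ether and the benzyl ester in one neutral operation; at 1 atm and room temperature the electron-rich aryl ketone and the C2–OAr bond should survive, and C2 is never exposed to base or strong acid.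

**Compound list**

1 | syringic acid (4-hydroxy-3,5-dimethoxybenzoic acid) | COc1cc(C(=O)O)cc(OC)c1O | starting material
2 | benzyl bromide | BrCc1ccccc1 | starting material
3 | benzyl 4-hydroxy-3,5-dimethoxybenzoate | COc1cc(C(=O)OCc2ccccc2)cc(OC)c1O | intermediate
4 | methyl bromoacetate | COC(=O)CBr | starting material
5 | methyl 2-[4-(benzyloxycarbonyl)-2,6-dimethoxyphenoxy]acetate | COC(=O)COc1c(OC)cc(C(=O)OCc2ccccc2)cc1OC | intermediate
6 | benzyl 4-(benzyloxy)-3,5-dimethoxybenzoate (benzyl O-benzylsyringate; formed in the flask in step 3, not isolated) | COc1cc(C(=O)OCc2ccccc2)cc(OC)c1OCc1ccccc1 | intermediate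
7 | 4-(benzyloxy)-3,5-dimethoxybenzoic acid | COc1cc(C(=O)O)cc(OC)c1OCc1ccccc1 | intermediate
8 | 1-[4-(benzyloxy)-3,5-dimethoxybenzoyl]-1H-imidazole | COc1cc(C(=O)n2ccnc2)cc(OC)c1OCc1ccccc1 | intermediate
9 | lithium enolate of 5, drawn in the chelated geometry with O–Li cis to the aryloxy oxygen (formed in the flask in step 5, not isolated) | [Li]O/C(OC)=C\Oc1c(OC)cc(C(=O)OCc2ccccc2)cc1OC | intermediate
10 | racemic methyl 3-[4-(benzyloxy)-3,5-dimethoxyphenyl]-2-[4-(benzyloxycarbonyl)-2,6-dimethoxyphenoxy]-3-oxopropanoate | COC(=O)C(Oc1c(OC)cc(C(=O)OCc2ccccc2)cc1OC)C(=O)c1cc(OC)c(OCc2ccccc2)c(OC)c1 | intermediate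
11 | methyl (2S,3R)-3-[4-(benzyloxy)-3,5-dimethoxyphenyl]-2-[4-(benzyloxycarbonyl)-2,6-dimethoxyphenoxy]-3-hydroxypropanoate | COc1cc([C@@H](O)[C@@H](C(=O)OC)Oc2c(OC)cc(C(=O)OCc3ccccc3)cc2OC)cc(OC)c1OCc1ccccc1 | intermediate
12 | benzyl 4-{[(1R,2R)-1-[4-(benzyloxy)-3,5-dimethoxyphenyl]-1,3-dihydroxypropan-2-yl]oxy}-3,5-dimethoxybenzoate | COc1cc([C@@H](O)[C@@H](CO)Oc2c(OC)cc(C(=O)OCc3ccccc3)cc2OC)cc(OC)c1OCc1ccccc1 | intermediate
13 | benzyl 4-{[(2R)-1-[4-(benzyloxy)-3,5-dimethoxyphenyl]-3-hydroxy-1-oxopropan-2-yl]oxy}-3,5-dimethoxybenzoate | COc1cc(C(=O)[C@@H](CO)Oc2c(OC)cc(C(=O)OCc3ccccc3)cc2OC)cc(OC)c1OCc1ccccc1 | intermediate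
14 | 4-{[(2R)-3-hydroxy-1-(4-hydroxy-3,5-dimethoxyphenyl)-1-oxopropan-2-yl]oxy}-3,5-dimethoxybenzoic acid | COc1cc(C(=O)[C@@H](CO)Oc2c(OC)cc(C(=O)O)cc2OC)cc(OC)c1O | target

**Step count**

Total steps: 9. Longest linear sequence: 7 steps (steps 3, 4, 5, 6, 7, 8, 9 from syringic acid; the branch through steps 1 and 2 is equally long).

**Steps most likely to fail**

Step 6. The two equilibrating enantiomers of 10 may not be discriminated well enough; a low syn to anti ratio would reappear after step 8 as low enantiomeric purity at C2. Hydride transfer to the electron-rich aroyl group may also be too slow. The fallback replaces the reduction by an auxiliary-controlled aldol reaction. Setting out from 5, the aliphatic methyl ester is hydrolysed selectively (LiOH, THF/H2O, 0 °C) to 2-[4-(benzyloxycarbonyl)-2,6-dimethoxyphenoxy]acetic acid F1. Its pivalic mixed anhydride (PivCl, Et3N) is coupled with lithiated (S)-4-benzyloxazolidin-2-one to give (4S)-4-benzyl-3-{2-[4-(benzyloxycarbonyl)-2,6-dimethoxyphenoxy]acetyl}oxazolidin-2-one F2. The Z boron enolate (Bu2BOTf, iPr2NEt, CH2Cl2, −78 °C) is added to commercial 4-(benzyloxy)-3,5-dimethoxybenzaldehyde in an Evans syn aldol reaction. This should give (4S)-4-benzyl-3-{(2S,3R)-3-[4-(benzyloxy)-3,5-dimethoxyphenyl]-2-[4-(benzyloxycarbonyl)-2,6-dimethoxyphenoxy]-3-hydroxypropanoyl}oxazolidin-2-one F3, with the same spatial arrangement as 11. LiBH4 (THF, 0 °C) then removes the auxiliary reductively and gives diol 12, where the route is rejoined before step 8.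

Step 5. C-acylation may stay incomplete, the enolate may be acylated on oxygen, or the hindered 1,3-dicarbonyl product may undergo retro-Claisen cleavage on work-up. The fallback forms the C2–O bond last. Setting out from 8, Masamune–Brooks homologation with potassium methyl malonate (MgCl2, Et3N, MeCN, rt) gives, after decarboxylation, methyl 3-[4-(benzyloxy)-3,5-dimethoxyphenyl]-3-oxopropanoate F4. Bromination of the active methylene with NBS gives racemic methyl 2-bromo-3-[4-(benzyloxy)-3,5-dimethoxyphenyl]-3-oxopropanoate F5. Displacement of bromide by the phenoxide of 3 (K2CO3, acetone, rt) gives 10, where the route is rejoined before step 6.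

Step 9. Hydrogen may be taken up beyond debenzylation, either by hydrogenolysis of the C2–OAr bond next to the ketone or by reduction of the aryl ketone. The fallback reverses the order of the last two operations so that no ketone is present during hydrogenolysis. Setting out from diol 12, hydrogenolysis (H2, Pd/C, EtOAc/MeOH, rt) gives 4-{[(1R,2R)-1,3-dihydroxy-1-(4-hydroxy-3,5-dimethoxyphenyl)propan-2-yl]oxy}-3,5-dimethoxybenzoic acid F6. DDQ in 1,4-dioxane then oxidises the p-hydroxybenzylic alcohol, a known selective oxidation of such phenols, and arrives at 14.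

**Further compounds**

F1 | step 6 | 2-[4-(benzyloxycarbonyl)-2,6-dimethoxyphenoxy]acetic acid | OC(=O)COc1c(OC)cc(C(=O)OCc2ccccc2)cc1OC
F2 | step 6 | (4S)-4-benzyl-3-{2-[4-(benzyloxycarbonyl)-2,6-dimethoxyphenoxy]acetyl}oxazolidin-2-one | O=C(COc1c(OC)cc(C(=O)OCc2ccccc2)cc1OC)N1[C@@H](Cc2ccccc2)COC1=O
F3 | step 6 | (4S)-4-benzyl-3-{(2S,3R)-3-[4-(benzyloxy)-3,5-dimethoxyphenyl]-2-[4-(benzyloxycarbonyl)-2,6-dimethoxyphenoxy]-3-hydroxypropanoyl}oxazolidin-2-one | COc1cc([C@@H](O)[C@@H](C(=O)N2[C@@H](Cc3ccccc3)COC2=O)Oc2c(OC)cc(C(=O)OCc3ccccc3)cc2OC)cc(OC)c1OCc1ccccc1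
F4 | step 5 | methyl 3-[4-(benzyloxy)-3,5-dimethoxyphenyl]-3-oxopropanoate | COC(=O)CC(=O)c1cc(OC)c(OCc2ccccc2)c(OC)c1
F5 | step 5 | racemic methyl 2-bromo-3-[4-(benzyloxy)-3,5-dimethoxyphenyl]-3-oxopropanoate | COC(=O)C(Br)C(=O)c1cc(OC)c(OCc2ccccc2)c(OC)c1
F6 | step 9 | 4-{[(1R,2R)-1,3-dihydroxy-1-(4-hydroxy-3,5-dimethoxyphenyl)propan-2-yl]oxy}-3,5-dimethoxybenzoic acid | COc1cc([C@@H](O)[C@@H](CO)Oc2c(OC)cc(C(=O)O)cc2OC)cc(OC)c1O
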